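**Retrosynthetic overview**
1. Feature: the west dihydrofuran (O1, C2 bearing 4-hydroxyphenyl, C3) fused to the central 1,3-dioxygenated benzene is a (2S)-flavanone skeleton in which benzo carbon C4a is bonded to C3 instead of to the carbonyl carbon C4. West C2 is (S), as in naringenin, and the old 5-oxygen marks the central-ring carbon that carries the seven-ring CH2.
2. Last operations: sevenfold O-demethylation. Before it, the east furan is made by [4+1] annulation of a central-ring o-quinone methide with a chiral 4-methoxybenzyl sulfonium ylide.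
3. Seven-membered ring: the bond from the CH(aryl) carbon to ring B (the resorcinol ring on west C3) comes from Friedel–Crafts closure of a protonated 4-methoxystyryl group. It is closed before the east aryl group exists, because afterwards two mirror-related resorcinol rings would flank the styryl group.
4. The styryl group comes from the aryl triflate (Suzuki–Miyaura) and ring B from the C3 carboxyl group (decarboxylative arylation). The ester and the west furan come from oxidative ring contraction of a 5-triflyloxyflavanone made in three steps from (S)-naringenin.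
5. Ring order: west furan (step 4), seven-membered ring (step 8), east furan (step 14).

Key step: step 4

Assumption: (S)-naringenin is bought as the single (2S) enantiomer; the enantiomeric purity is to be checked on 4 by chiral HPLC and, if needed, raised there by recrystallisation.
Assumption: benzylide 23 is taken to react through the same open face as the benzylides of this sulfide do with C=O and C=N acceptors; if the sense proved opposite, the mirror-image sulfide (from (R)-limonene) would be used.
Numbering remark for 13–18: C1 is west C3. C2–C7 is ring B. C8 is the seven-ring CH(aryl) and C9 the seven-ring CH2. C10–C14 and C17 form the central ring (C11 the free CH next to C10, C12 the oxygenated carbon, C13 the CH between the two oxygens). O15 and C16 are the west furan O and C2.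

Step 1
Reactants: 1 (2S)-naringenin
Product: 2 (2S)-7-benzyloxy-5-hydroxy-2-(4-hydroxyphenyl)chroman-4-one
Conditions: BnBr (1.05 equiv), KHCO3 (1.2 equiv), DMF, 40 °C
Reagents that add atoms: benzyl bromide, BrCc1ccccc1
Why: Williamson etherification under acidity control: hydrogen carbonate ionises only the 7-OH (para to the carbonyl group), while the 5-OH is chelated and the 4'-OH stays protonated, so neither a 4'-phenoxide (quinone methide opening) nor a C3 enolate (chalcone opening) that could racemise C2 is formed.

Step 2
Reactants: 2 (2S)-7-benzyloxy-5-hydroxy-2-(4-hydroxyphenyl)chroman-4-one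
Product: 3 (2S)-7-benzyloxy-5-hydroxy-2-(4-methoxyphenyl)chroman-4-one
Conditions: MeOH (1.1 equiv), PPh3 (1.1 equiv), DIAD (1.1 equiv), THF, 0 °C to rt
Reagents that add atoms: methanol, CO
Why: Mitsunobu etherification needs no external base; the free 4'-phenol reacts well ahead of the chelated, hindered 5-OH, and the phenoxide exists only as an ion pair that is methylated at once, so C2 should keep its configuration.

Step 3
Reactants: 3 (2S)-7-benzyloxy-5-hydroxy-2-(4-methoxyphenyl)chroman-4-one
Product: 4 (2S)-7-benzyloxy-2-(4-methoxyphenyl)-4-oxochroman-5-yl trifluoromethanesulfonate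
Conditions: Tf2O (1.2 equiv), pyridine (3 equiv), CH2Cl2, -10 to 0 °C
Reagents that add atoms: trifluoromethanesulfonic anhydride, O=S(=O)(OS(=O)(=O)C(F)(F)F)C(F)(F)F
Why: O-sulfonylation of the last free phenol: the anhydride is reactive enough to override the hydrogen bond to the carbonyl group, and pyridine is too weak a base to enolise C3, so C2 is untouched.

Step 4
Reactants: 4 (2S)-7-benzyloxy-2-(4-methoxyphenyl)-4-oxochroman-5-yl trifluoromethanesulfonate
Product: 7 methyl (2S,3S)-6-benzyloxy-2-(4-methoxyphenyl)-4-(trifluoromethylsulfonyloxy)-2,3-dihydrobenzofuran-3-carboxylate (trans), via enol ether 5 (not isolated), via iodane ketal 6 (not isolated)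
Conditions: PhI(OAc)2 (1.15 equiv), H2SO4 (cat.), HC(OMe)3, 0 °C to rt
Reagents that add atoms: trimethyl orthoformate, COC(OC)OC
Why: Acidic orthoformate turns ketone 4 into enol ether 5, the iodine reagent attacks C3 on the face away from the equatorial C2 aryl group and methanol caps C4, which gives ketal 6 with an equatorial C3–I bond that is antiperiplanar to the C4–C4a ring bond. As iodobenzene leaves, the ipso carbon C4a bridges to C3 (phenonium-type transition state) and C4 is left as a dimethoxycarbenium ion that is demethylated to the methyl ester; this is the known hypervalent-iodine ring contraction (oxidative 1,2-aryl shift) of flavanones to trans-2-aryl-2,3-dihydrobenzofuran-3-carboxylates. The dihydrofuran is closed by contraction, not by a fresh cyclisation: in the ring O1–C2–C3–C4–C4a–C8a the bond C4a–C3 forms (formally a 3-exo-tet ipso attack) while C4–C4a breaks, so C4 leaves the ring. C2 is never touched and keeps the (S) configuration of naringenin, whereas C3 is inverted in the shift, so the trans iodane gives the trans (3S) ester, which is also the more stable epimer. The step needs migration of C4a in preference to the C2 anisyl group (isoflavone) and to elimination (flavone): the two ketal oxygens push only the substituent on C4, the diequatorial conformer of 6 aligns only ring bonds with C–I, and the para benzyloxy group and the ortho ring oxygen keep C4a a good migrating carbon in spite of the triflate. Acid opening to the chalcone, which would erode C2, is held back because the carbonyl group is masked early as 5 and 6 and the temperature stays at or below rt.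

Step 5
Reactants: 7 methyl (2S,3S)-6-benzyloxy-2-(4-methoxyphenyl)-4-(trifluoromethylsulfonyloxy)-2,3-dihydrobenzofuran-3-carboxylate
Product: 8 (2S,3S)-6-benzyloxy-2-(4-methoxyphenyl)-4-(trifluoromethylsulfonyloxy)-2,3-dihydrobenzofuran-3-carboxylic acid
Conditions: Me3SnOH (8 equiv), ClCH2CH2Cl, 70 °C; then 1 M HCl wash
Reagents that add atoms: trimethyltin hydroxide, C[Sn](C)(C)O
Why: Tin hydroxide ester cleavage: the neutral reagent delivers OH to the ester carbonyl without forming the C3 enolate, whose β-elimination of the ring phenoxide would destroy C2, and it should leave the aryl sulfonate alone.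

Step 6
Reactants: 8 (2S,3S)-6-benzyloxy-2-(4-methoxyphenyl)-4-(trifluoromethylsulfonyloxy)-2,3-dihydrobenzofuran-3-carboxylic acid; 9 1-bromo-3,5-dimethoxybenzene
Product: 10 (2S,3S)-6-benzyloxy-3-(3,5-dimethoxyphenyl)-2-(4-methoxyphenyl)-2,3-dihydrobenzofuran-4-yl trifluoromethanesulfonate (trans)
Conditions: NiBr2(dme) (10 mol %), dtbbpy (12 mol %), 4CzIPN (3 mol %), Cs2CO3 (1.5 equiv), 9 (2 equiv), DMF, 450 nm LED, rt
Reagents that add atoms: none
Why: Nickel/photoredox decarboxylative C(sp3)–C(sp2) arylation: the excited dye oxidises the carboxylate, loss of CO2 gives the secondary benzylic C3 radical (its C2–O bond lies near the nodal plane, so β-scission is slow), the aryl-nickel bromide from 9 captures it on the face away from the C2 anisyl group and reductive elimination sets C3 as (S), trans, while bipyridine-bound nickel inserts into C–Br much faster than into the hindered, electron-rich C–OTf bond.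

Step 7
Reactants: 10 (2S,3S)-6-benzyloxy-3-(3,5-dimethoxyphenyl)-2-(4-methoxyphenyl)-2,3-dihydrobenzofuran-4-yl trifluoromethanesulfonate; 11 (E)-2-(4-methoxyphenyl)vinylboronic acid
Product: 12 (2S,3S)-6-benzyloxy-3-(3,5-dimethoxyphenyl)-2-(4-methoxyphenyl)-4-[(E)-2-(4-methoxyphenyl)ethenyl]-2,3-dihydrobenzofuran
Conditions: Pd(OAc)2 (5 mol %), SPhos (10 mol %), K3PO4 (3 equiv), THF/H2O 10:1, 60 °C
Reagents that add atoms: none
Why: Suzuki–Miyaura coupling: the bulky electron-rich biarylphosphine lets zerovalent palladium insert into the hindered C–OTf bond, no base-labile stereocentre is left, and the alkene geometry has no bearing on step 8.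

Step 8
Reactants: 12 (2S,3S)-6-benzyloxy-3-(3,5-dimethoxyphenyl)-2-(4-methoxyphenyl)-4-[(E)-2-(4-methoxyphenyl)ethenyl]-2,3-dihydrobenzofuran
Product: 13 (1S,8S,16S)-12-benzyloxy-4,6-dimethoxy-8,16-bis(4-methoxyphenyl)-15-oxatetracyclo[8.6.1.0(2,7).0(14,17)]heptadeca-2(7),3,5,10(17),11,13-hexaene
Conditions: TsOH·H2O (0.3 equiv), CH2Cl2/(CF3)2CHOH 4:1, 0.01 M, 0 °C to rt
Reagents that add atoms: none
Why: Intramolecular Friedel–Crafts hydroarylation, the acid cyclisation known for ε-viniferin-type stilbenes: protonation at the alkene carbon next to the central ring gives the 4-methoxybenzyl cation, the doubly activated ortho carbon of ring B attacks it (7-endo), and the new centre is set (S) by the substrate, because only the closure that puts the anisyl group pseudoaxial, on the side of west C3–H and away from the adjacent methoxy group of ring B, escapes severe peri strain, with the reversibility of the alkylation favouring the same isomer.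

Step 9
Reactants: 13 benzyl ether of the tetracyclic core
Product: 14 (1S,8S,16S)-4,6-dimethoxy-8,16-bis(4-methoxyphenyl)-15-oxatetracyclo[8.6.1.0(2,7).0(14,17)]heptadeca-2(7),3,5,10(17),11,13-hexaen-12-ol
Conditions: H2 (1 atm), 10% Pd/C, EtOAc/MeOH, rt
Reagents that add atoms: none
Why: Hydrogenolysis of the aryl benzyl ether: the exposed O–CH2Ph bond is cleaved well before the hindered cyclic benzylic C16–O bond, and no alkene is left in the molecule.

Step 10
Reactants: 14 tetracyclic phenol
Product: 15 (1S,8S,16S)-12-hydroxy-4,6-dimethoxy-8,16-bis(4-methoxyphenyl)-15-oxatetracyclo[8.6.1.0(2,7).0(14,17)]heptadeca-2(7),3,5,10(17),11,13-hexaene-11-carbaldehyde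
Conditions: MgCl2 (3 equiv), Et3N (6 equiv), (CH2O)n (10 equiv), MeCN, reflux; 1 M HCl work-up
Reagents that add atoms: paraformaldehyde (as formaldehyde), C=O
Why: Casnati–Skattebøl ortho-formylation: only the ring that carries the magnesium phenoxide reacts, so ring B and the anisyl rings are spared, and of the two ortho carbons C11 (para to the furan oxygen) should be attacked, as in orcinol-type phenols and 6-hydroxy-2,3-dihydrobenzofurans, rather than C13, which is wedged between two oxygens next to the ring fusion.

Step 11
Reactants: 15 tetracyclic salicylaldehyde; 9 1-bromo-3,5-dimethoxybenzene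
Product: 17 11-[(3,5-dimethoxyphenyl)(hydroxy)methyl] derivative of phenol 14 (both carbinol epimers), via Grignard reagent 16 (not isolated)
Conditions: 9 (3 equiv), Mg, THF, rt to 40 °C; then 15, THF, -20 °C to rt; aqueous work-up
Reagents that add atoms: none
Why: Grignard 1,2-addition to the aldehyde after one equivalent has deprotonated the phenol; the carbinol configuration is irrelevant because this carbon becomes planar in step 14.

Step 12
Reactants: 17 o-hydroxybenzhydrol
Product: 18 11-[(3,5-dimethoxyphenyl)(4-methylphenylsulfonyl)methyl] derivative of phenol 14 (both epimers)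
Conditions: p-TolSO2Na (3 equiv), HCO2H/H2O/THF, rt
Reagents that add atoms: sodium p-toluenesulfinate, Cc1ccc(S(=O)[O-])cc1.[Na+]
Why: SN1 substitution through the strongly stabilised o-hydroxybenzhydryl cation, which sulfinate captures at sulfur to give a stable sulfone that releases the o-quinone methide with mild base.

Step 13
Reactants: 19 (1S,4S,5S)-4,7,7-trimethyl-6-thiabicyclo[3.2.1]octane (isothiocineole; commercial, also one step from (S)-limonene and sulfur); 20 4-methoxybenzyl alcohol
Product: 21 (1S,4S,5S)-6-(4-methoxybenzyl)-4,7,7-trimethyl-6-thiabicyclo[3.2.1]octan-6-ium tetrafluoroborate (benzyl group exo on sulfur)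
Conditions: HBF4·OEt2 (1.05 equiv), CH2Cl2, 0 °C to rt; precipitation with Et2O
Reagents that add atoms: tetrafluoroboric acid (diethyl ether complex), [H+].F[B-](F)(F)F
Why: S-alkylation of the sulfide by the 4-methoxybenzyl cation set free from the alcohol; only the exposed exo lone pair is alkylated, which gives one sulfonium diastereomer, and the non-nucleophilic anion prevents reversal.

Step 14
Reactants: 18 o-quinone methide precursor sulfone; 21 chiral 4-methoxybenzyl sulfonium tetrafluoroborate
Product: 24 hepta-O-methyl ether of the target (west 2S,3S; seven-ring CH S; east 2R,3R), via quinone methide 22 (not isolated), via sulfonium benzylide 23 (not isolated)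
Conditions: 21 (1.8 equiv), Cs2CO3 (4 equiv), CH2Cl2/MeCN, 0 °C to rt
Reagents that add atoms: none
Why: Proposed new method: base expels toluenesulfinate from 18 to give o-quinone methide 22 and deprotonates 21 to benzylide 23, 23 adds through its one open face to the exocyclic carbon of 22, and the rearomatised phenoxide displaces the sulfide at the benzylic carbon with inversion (5-exo-tet); only the betaine that can hold the two aryl groups anti closes quickly, so the sulfide fixes east C2 as (R) and the trans closure relays this to east C3 as (R), an external control that is needed because the stereocentres of the core lie too far from the planar quinone methide to choose its face; the closest known reactions are the trans-selective [4+1] annulation of o-quinone methides from 2-(sulfonylmethyl)phenols with carbonyl-stabilised sulfur ylides and the asymmetric epoxidation and aziridination with benzylides of this same sulfide.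

Step 15
Reactants: 24 hepta-O-methyl ether of the target
Product: 25 target CNP0136963.1
Conditions: BBr3 (20 equiv), CH2Cl2, -78 °C to rt; then ice/water
Reagents that add atoms: none
Why: Lewis-acid cleavage of all seven aryl methyl ethers; no alkene is left to cyclise, and should a furan C2–O bond ionise it can only re-close trans to its fixed C3 neighbour, so no stereocentre is lost.

**Compound list**
1 | (2S)-naringenin | O=C1C[C@@H](c2ccc(O)cc2)Oc2cc(O)cc(O)c12 | starting material
2 | (2S)-7-benzyloxy-5-hydroxy-2-(4-hydroxyphenyl)chroman-4-one | O=C1C[C@@H](c2ccc(O)cc2)Oc2cc(OCc3ccccc3)cc(O)c12 | intermediate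
3 | (2S)-7-benzyloxy-5-hydroxy-2-(4-methoxyphenyl)chroman-4-one | O=C1C[C@@H](c2ccc(OC)cc2)Oc2cc(OCc3ccccc3)cc(O)c12 | intermediate
4 | (2S)-7-benzyloxy-2-(4-methoxyphenyl)-4-oxochroman-5-yl trifluoromethanesulfonate | O=C1C[C@@H](c2ccc(OC)cc2)Oc2cc(OCc3ccccc3)cc(OS(=O)(=O)C(F)(F)F)c12 | intermediate
5 | (2S)-7-benzyloxy-4-methoxy-2-(4-methoxyphenyl)-2H-chromen-5-yl trifluoromethanesulfonate (enol ether) | COC1=C[C@@H](c2ccc(OC)cc2)Oc2cc(OCc3ccccc3)cc(OS(=O)(=O)C(F)(F)F)c12 | intermediate
6 | 3-[acetoxy(phenyl)iodanyl]-7-benzyloxy-4,4-dimethoxy-2-(4-methoxyphenyl)chroman-5-yl trifluoromethanesulfonate, iodine trans to the C2 aryl group ((2R,3R) by CIP, C2 spatially unchanged) | COC1(OC)[C@H](I(OC(C)=O)c2ccccc2)[C@@H](c2ccc(OC)cc2)Oc2cc(OCc3ccccc3)cc(OS(=O)(=O)C(F)(F)F)c12 | intermediate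
7 | methyl (2S,3S)-6-benzyloxy-2-(4-methoxyphenyl)-4-(trifluoromethylsulfonyloxy)-2,3-dihydrobenzofuran-3-carboxylate | COC(=O)[C@H]1c2c(OS(=O)(=O)C(F)(F)F)cc(OCc3ccccc3)cc2O[C@@H]1c1ccc(OC)cc1 | intermediate
8 | (2S,3S)-6-benzyloxy-2-(4-methoxyphenyl)-4-(trifluoromethylsulfonyloxy)-2,3-dihydrobenzofuran-3-carboxylic acid | OC(=O)[C@H]1c2c(OS(=O)(=O)C(F)(F)F)cc(OCc3ccccc3)cc2O[C@@H]1c1ccc(OC)cc1 | intermediate
9 | 1-bromo-3,5-dimethoxybenzene | COc1cc(Br)cc(OC)c1 | starting material
10 | (2S,3S)-6-benzyloxy-3-(3,5-dimethoxyphenyl)-2-(4-methoxyphenyl)-2,3-dihydrobenzofuran-4-yl trifluoromethanesulfonate | COc1cc(OC)cc(c1)[C@H]1c2c(OS(=O)(=O)C(F)(F)F)cc(OCc3ccccc3)cc2O[C@@H]1c1ccc(OC)cc1 | intermediate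
11 | (E)-2-(4-methoxyphenyl)vinylboronic acid | COc1ccc(/C=C/B(O)O)cc1 | starting material
12 | (2S,3S)-6-benzyloxy-3-(3,5-dimethoxyphenyl)-2-(4-methoxyphenyl)-4-[(E)-2-(4-methoxyphenyl)ethenyl]-2,3-dihydrobenzofuran | COc1cc(OC)cc(c1)[C@H]1c2c(/C=C/c3ccc(OC)cc3)cc(OCc3ccccc3)cc2O[C@@H]1c1ccc(OC)cc1 | intermediate
13 | (1S,8S,16S)-12-benzyloxy-4,6-dimethoxy-8,16-bis(4-methoxyphenyl)-15-oxatetracyclo[8.6.1.0(2,7).0(14,17)]heptadeca-2(7),3,5,10(17),11,13-hexaene | COc1ccc([C@@H]2Cc3c4c(cc(OCc5ccccc5)c3)O[C@H](c3ccc(OC)cc3)[C@H]4c3cc(OC)cc(OC)c32)cc1 | intermediate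
14 | 12-ol of the same tetracycle (1S,8S,16S) | COc1ccc([C@@H]2Cc3c4c(cc(O)c3)O[C@H](c3ccc(OC)cc3)[C@H]4c3cc(OC)cc(OC)c32)cc1 | intermediate
15 | 12-hydroxy-11-carbaldehyde of the same tetracycle (1S,8S,16S) | COc1ccc([C@@H]2Cc3c4c(cc(O)c3C=O)O[C@H](c3ccc(OC)cc3)[C@H]4c3cc(OC)cc(OC)c32)cc1 | intermediate
16 | (3,5-dimethoxyphenyl)magnesium bromide | COc1cc(OC)cc([Mg]Br)c1 | intermediate
17 | 11-[(3,5-dimethoxyphenyl)(hydroxy)methyl] derivative of 14, both carbinol epimers | COc1ccc([C@@H]2Cc3c4c(cc(O)c3C(O)c3cc(OC)cc(OC)c3)O[C@H](c3ccc(OC)cc3)[C@H]4c3cc(OC)cc(OC)c32)cc1 | intermediate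
18 | 11-[(3,5-dimethoxyphenyl)(4-methylphenylsulfonyl)methyl] derivative of 14, both epimers | COc1ccc([C@@H]2Cc3c4c(cc(O)c3C(c3cc(OC)cc(OC)c3)S(=O)(=O)c3ccc(C)cc3)O[C@H](c3ccc(OC)cc3)[C@H]4c3cc(OC)cc(OC)c32)cc1 | intermediate
19 | (1S,4S,5S)-4,7,7-trimethyl-6-thiabicyclo[3.2.1]octane | C[C@H]1CC[C@H]2C[C@@H]1SC2(C)C | starting material
20 | 4-methoxybenzyl alcohol | COc1ccc(CO)cc1 | starting material
21 | (1S,4S,5S)-6-(4-methoxybenzyl)-4,7,7-trimethyl-6-thiabicyclo[3.2.1]octan-6-ium tetrafluoroborate, benzyl exo | C[C@H]1CC[C@H]2C[C@@H]1[S@+](Cc1ccc(OC)cc1)C2(C)C.F[B-](F)(F)F | intermediate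
22 | o-quinone methide: 11-(3,5-dimethoxybenzylidene)-12-oxo form of the tetracycle (alkene geometry open) | COc1ccc([C@@H]2CC3=C4C(=CC(=O)C3=Cc3cc(OC)cc(OC)c3)O[C@H](c3ccc(OC)cc3)[C@H]4c3cc(OC)cc(OC)c32)cc1 | intermediate
23 | 4-methoxybenzylide of sulfonium salt 21 | C[C@H]1CC[C@H]2C[C@@H]1[S@+]([CH-]c1ccc(OC)cc1)C2(C)C | intermediate
24 | hepta-O-methyl ether of the target | COc1ccc([C@@H]2Cc3c4c(cc5c3[C@@H](c3cc(OC)cc(OC)c3)[C@H](c3ccc(OC)cc3)O5)O[C@H](c3ccc(OC)cc3)[C@H]4c3cc(OC)cc(OC)c32)cc1 | intermediate
25 | CNP0136963.1 | Oc1ccc([C@@H]2Cc3c4c(cc5c3[C@@H](c3cc(O)cc(O)c3)[C@H](c3ccc(O)cc3)O5)O[C@H](c3ccc(O)cc3)[C@H]4c3cc(O)cc(O)c32)cc1 | target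

**Step count**
Total step count: 15. Longest linear sequence: 14 (steps 1–12, 14, 15).

**Three steps most likely to fail**
1. Step 14 (the one new method).
What may go wrong: the benzylide may add with poor facial selectivity. It may also close in part to the cis furan, which carries the opposite east C3. The 4-methoxybenzyl group may be transferred from sulfur to the phenoxide or to sulfinate. The bulky ylide may be so slow that the quinone methide oligomerises.
Fallback with known chemistry only, from 18 back to 24: 18 is treated with commercial ethyl (dimethylsulfuranylidene)acetate and Cs2CO3 in CH2Cl2. This is the established [4+1] annulation of such sulfones with ester-stabilised ylides. It should give two trans diastereomers that differ in the east furan, the east-(2R,3R) ethyl ester F1 and the east-(2S,3S) ethyl ester F2. Because the core is one enantiomer, they can be separated by chromatography. Me3SnOH cleaves F1 to the east furan-2-carboxylic acid F3. F3 is then coupled with 4-bromoanisole under the conditions of step 6, for which α-oxy acids are standard substrates. The anisyl group enters trans to the east C3 aryl group and gives 24.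

2. Step 6.
What may go wrong: the hindered benzylic radical may be captured too slowly by nickel and be lost to dimerisation or hydrogen abstraction, or nickel may insert into the C–O bond of the triflate.
Fallback from 7 back to 12, in which the triflate is used up first and light is avoided: Suzuki–Miyaura coupling of 7 with 11 (Pd(OAc)2, SPhos, K3PO4) gives the styryl methyl ester F4. Me3SnOH gives the styryl acid F5. N-hydroxyphthalimide and diisopropylcarbodiimide give the redox-active ester F6. NiCl2(dme)/dtbbpy in THF/DMF at rt couples F6 with (3,5-dimethoxyphenyl)zinc chloride F7, made from 16 and ZnCl2. This thermal decarboxylative Negishi-type arylation is again trans to the C2 aryl group and gives 12.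

3. Step 4.
What may go wrong: the C2 anisyl group may shift instead of C4a, elimination may lead to the flavone, the iodine reagent may attack an electron-rich ring, or acid opening may erode the configuration at C2.
Fallback from 4 back to 7, a stepwise and non-oxidative version of the same 1,2-shift with bromide as leaving group (the α-halo ketal rearrangement used for 2-arylalkanoic esters): CuBr2 in EtOAc/CHCl3 at reflux brominates C3 without base to give the trans-3-bromoflavanone F8. HC(OMe)3, MeOH and TsOH (cat.) give its dimethyl ketal F9, which can be purified and checked for configuration. ZnBr2 (cat.) in warm toluene then triggers the shift of C4a to C3 with loss of bromomethane and gives 7.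

**Further compounds**
F1 | step 14 | ethyl ester: 24 with CO2Et in place of the east C2 anisyl group, east (2R,3R), trans | COc1ccc([C@@H]2Cc3c4c(cc5c3[C@@H](c3cc(OC)cc(OC)c3)[C@H](C(=O)OCC)O5)O[C@H](c3ccc(OC)cc3)[C@H]4c3cc(OC)cc(OC)c32)cc1
F2 | step 14 | diastereomeric ethyl ester, east (2S,3S), trans | COc1ccc([C@@H]2Cc3c4c(cc5c3[C@H](c3cc(OC)cc(OC)c3)[C@@H](C(=O)OCC)O5)O[C@H](c3ccc(OC)cc3)[C@H]4c3cc(OC)cc(OC)c32)cc1
F3 | step 14 | carboxylic acid from F1, east (2R,3R) | COc1ccc([C@@H]2Cc3c4c(cc5c3[C@@H](c3cc(OC)cc(OC)c3)[C@H](C(=O)O)O5)O[C@H](c3ccc(OC)cc3)[C@H]4c3cc(OC)cc(OC)c32)cc1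
F4 | step 6 | methyl (2S,3S)-6-benzyloxy-2-(4-methoxyphenyl)-4-[(E)-2-(4-methoxyphenyl)ethenyl]-2,3-dihydrobenzofuran-3-carboxylate | COC(=O)[C@H]1c2c(/C=C/c3ccc(OC)cc3)cc(OCc3ccccc3)cc2O[C@@H]1c1ccc(OC)cc1
F5 | step 6 | carboxylic acid from F4 | OC(=O)[C@H]1c2c(/C=C/c3ccc(OC)cc3)cc(OCc3ccccc3)cc2O[C@@H]1c1ccc(OC)cc1
F6 | step 6 | N-(acyloxy)phthalimide of F5 | O=C(ON1C(=O)c2ccccc2C1=O)[C@H]1c2c(/C=C/c3ccc(OC)cc3)cc(OCc3ccccc3)cc2O[C@@H]1c1ccc(OC)cc1
F7 | step 6 | (3,5-dimethoxyphenyl)zinc chloride | COc1cc(OC)cc([Zn]Cl)c1
F8 | step 4 | trans-3-bromo derivative of 4 ((2R,3R) by CIP, C2 spatially unchanged) | O=C1[C@H](Br)[C@@H](c2ccc(OC)cc2)Oc2cc(OCc3ccccc3)cc(OS(=O)(=O)C(F)(F)F)c12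
F9 | step 4 | 4,4-dimethyl ketal of F8 | COC1(OC)[C@H](Br)[C@@H](c2ccc(OC)cc2)Oc2cc(OCc3ccccc3)cc(OS(=O)(=O)C(F)(F)F)c12
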